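The ratio of coupling partner to left-handed substrate charged in the flask is 1.50, and the question is what that surplus is worth.

in all of them: left-handed substrate 0.065 M; right-handed substrate 0.065 M; protic impurity 3.25 mM
- Thursday's: coupling partner 0.049 M; free catalyst 72 µM; run made earlier
- Sunday's: coupling partner 0.20 M; free catalyst 72 µM; run made earlier
- Friday's: coupling partner 0.0975 M; free catalyst 36 µM; run made earlier
- flask: coupling partner 0.0975 M; free catalyst 72 µM; time 15 h

| run | time / h | right-handed substrate / % | left-handed substrate / % | left-handed product / % |
|---|---|---|---|---|
| Thursday's | 4.00 | 48.5 | 15.3 | 35.1 |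
| Thursday's | 8.00 | 50.2 | 16.7 | 35.5 |
| Thursday's | 10.0 | 50.2 | 13.0 | 35.4 |
| Thursday's | 15.0 | 47.8 | 14.2 | 34.3 |
| Thursday's | 20.0 | 47.7 | 15.5 | 34.0 |
| Sunday's | 1.33 | 46.5 | 0 | 51.1 |
| Sunday's | 2.50 | 44.3 | 0 | 49.6 |
| Sunday's | 5.00 | 40.4 | 0.2 | 50.9 |
| Sunday's | 10.0 | 31.0 | 0 | 48.2 |
| Sunday's | 20.0 | 17.8 | 0 | 50.9 |
| Friday's | 1.33 | 49.3 | 5.1 | 46.5 |
| Friday's | 2.50 | 50.6 | 0.5 | 47.7 |
| Friday's | 5.00 | 47.7 | 0 | 49.7 |
| Friday's | 10.0 | 48.5 | 0.6 | 51.3 |
| Friday's | 20.0 | 43.4 | 0.5 | 50.2 |

(standard deviation of a reading: 1 percentage point)

- free catalyst is single-handed; left-handed substrate and right-handed substrate are mirror images of each other, charged as a racemate, each of them at the stated concentration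

- whether the excess of right-handed substrate over left-handed substrate among what is left of the two reaches 98% by 15 h (no / yes)
- the highest excess of right-handed substrate over left-handed substrate among what is left of the two up to 15 h

I build the flask up one process at a time. With the main step alone, one coupling partner per left-handed substrate (the substrate being the one the catalyst prefers), 0.0325 M of partner stands over. Now I add the protic impurity. Thursday's product holds at 35.5%, and partner less impurity gives 35.2%, so I let the impurity take partner one for one. That lowers the surplus to 0.0292 M. This spare partner, the partner left once impurity and left-handed substrate have each taken their charge, is what I carry. While it stays positive, the left-handed substrate keeps finding partner; Friday's flask, with the same charge and half the catalyst, reads 0% of it at 5.00 h.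

Last comes the right-handed substrate, which eats the spare. Sunday's right-handed substrate, at this catalyst charge, falls at 0.0514 h⁻¹ with about 0.109 M of partner present. Holding c(right-handed substrate) at its charge makes the loss of spare pseudo-first-order, with constant 0.0308 h⁻¹. Integrated, c(coupling partner) is the spare times the exponential of minus that constant times time, so 0.0184 M remains at 15 h. I therefore expect the excess to be reached.

The forecast says yes, with a top of 99.9% (range 99% to 100%), holding that “the reaction stops once partner is gone”.

The flask gives yes and 100%, the wanted excess standing at 0.873 h.

    coupling partner + catalyst intermediate A → free catalyst + left-handed product (k = 425 M⁻¹ min⁻¹)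
    coupling partner + catalyst intermediate B → free catalyst + right-handed product (k = 24.0 M⁻¹ min⁻¹)
    free catalyst + right-handed substrate ⇌ catalyst intermediate B (K = 5.50 M⁻¹, k = 35500 M⁻¹ min⁻¹)
    coupling partner + protic impurity → quenched reagent (k = 37.7 M⁻¹ min⁻¹)
    coupling partner → decomposition product (k = 1.69 × 10⁻⁵ min⁻¹)
    free catalyst + left-handed substrate ⇌ catalyst intermediate A (K = 380 M⁻¹, k = 99400 M⁻¹ min⁻¹)

In the flask the spare was 30.0% of the partner's charge, and 20% remains at 15.0 h, while right-handed product has grown to 6.93%. The excess at 15 h depends on the undoing of catalyst intermediate B into free catalyst and right-handed substrate. In the same flask with that undoing taken away, where a negative value means left-handed substrate in excess, the excess at 15 h is −80.8% against 100%.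

All runs stem from a simulated flask on assumed constants, and the scatter is random.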